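A plateau is easily read as a fixed yield of the chemistry, yet J levels off differently in Friday's flask and Saturday's, which differ in their L charge and share the same D and G.

all flasks: D 80 mM; G 24 mM
- Friday's: L 1 M; the very flask that is asked about, followed so far
- Saturday's: L 2 M; run made earlier
- flask: L 1.0 M; time 50 min

- Friday's (time / min: L / %, J / %, Q / %): 0.500: 63.3, 3.5, 33.5; 1.50: 23.6, 9.1, 67.0; 3.00: 5.0, 11.5, 82.6; 4.00: 0.8, 12.3, 86.5; 6.00: 0, 12.8, 86.6; 8.00: 0, 13.7, 87.1; 10.0: 0.5, 13.2, 86.2
- Saturday's (time / min: L / %, J / %, Q / %): 1.00: 36.8, 8.7, 54.0; 3.00: 3.0, 16.6, 79.2; 6.00: 0, 17.5, 81.8; 8.00: 0, 17.4, 82.3; 12.0: 0, 17.1, 83.0; 15.0: 0, 17.5, 82.5; 20.0: 0, 17.7, 81.5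

(scatter of a reading: 0.5 percentage points)

- the reaction counts as stopped when no species that holds the L changes by six tenths of a point or more over the second half of the time

- why nothing more happens at 50 min, or that something still does (no working catalyst is left / it is still moving / forward and back rates have come level / all of L has reacted)
- part of the L gone at 50 min
- the J standing at 50 min, as a percentage of the L charged
- the Q standing at 50 min, as a percentage of the L charged
- amount of J if the flask were left three thousand times as long, in percent of the L charged

The ledger follows the L charged, entry by entry. In Friday's run, the opening entry, up to 0.500 min, pays J 3.5% and Q 33.5%, a split of 0.104 J per Q. The next entry, up to 3.00 min, pays at 0.163, a higher split than the opening one.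

The books then close. In Friday's run the half-life of L, read at 1.50 min, is about 0.720 min, which makes 50 min some 69.4 half-lives, and L already reads 0% at 6.00 min.

What carries over is the closing split, J over Q once L reads zero, a selectivity under kinetic rather than thermodynamic control. As a reading, it averages 0.153 over Friday's last three readings and 0.212 over Saturday's last five. Saturday's L charge is twice Friday's, so the charge exponent, the logarithm of the ratio of closing splits over that of the ratio of L charges with D and G held, reads 0.474. This ledger puts the flask's J at 13.3%. Saturday's J reads 17.5% at 6.00 min and 17.7% at 20.0 min, each reading good to 0.5 percentage points.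

The forecast says all of L has reacted, with 100% of L gone (99.5% to 100%), J 13.2% (12.5% to 13.9%) and Q 86.7% (86% to 87.4%). After the long wait it has J at 13.2% (11.5% to 14.2%). Of the two charges it says: “so these look like kinetically set branching yields, not an equilibrium”.

The simulated flask gives all of L has reacted: 100% of L gone, J 13.2%, Q 86.8%, and J 13.2% after the long wait.

    L + D → E + J (k = 0.0120 L mol⁻¹ s⁻¹)
    L + E → J + E, rate k2*[E]*[L] (k = 0.100 L mol⁻¹ s⁻¹)
    L → Q (k = 0.0140 s⁻¹)
    D + G → X (k = 340 L mol⁻¹ s⁻¹)

The flask's closing split stands at 0.152. The exponent 0.474 carries the reading 0.153 to a neighbouring flask, the same flask with 0.25 M of L, a quarter of the charge. The reckoning gives 0.0792 J per Q, which puts J at 7.34% of the L charged. In that neighbour, L ends at 0% of its charge and D at 57% of its own. The neighbour closes at a split of 0.0807, with J 7.47% and Q 92.5%.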